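**Strategy**

Everything rests on cutting the O1–C2 bond of the pyranone ring (ring B) of the chroman-4-one. C2 with its methyl group, the homogeranyl chain, C3 and C4 form an intact farnesyl skeleton (C2 = farnesyl C3, C4 = farnesyl C1). The quaternary ether centre is therefore made by palladium-catalysed asymmetric allylic etherification at the methyl-bearing terminus of achiral (2E,6E)-farnesyl methyl carbonate with an ortho-bromophenol that supplies the benzene ring (ring A) and the C6 carboxyl as a tert-butyl ester. One operation forms O1–C2, sets C2 as S and leaves a vinyl group that is C3–C4; oxidation of its terminus and closure onto the brominated carbon C4a complete ring B.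

Key step: step 3

Assumption (chemistry): the (S,S) ligand is taken to give the 3S ether from the 2E carbonate, by analogy with related E-configured trisubstituted allyl carbonates; this sense is recalled, not derived, and is to be checked on the first run against material made with racemic ligand, the (R,R) ligand being used instead if it is opposite.

**Route**

Step 1
Reactants: 1 (2E,6E)-farnesol; 2 methyl chloroformate
Product: 3 (2E,6E)-farnesyl methyl carbonate
Conditions: ClCO2Me (1.3 equiv), pyridine (2 equiv), CH2Cl2, 0 °C → rt
Reagents that add atoms: methyl chloroformate (2), COC(=O)Cl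
Why: Alkoxycarbonylation (O-acylation) of a primary allylic alcohol by a chloroformate with pyridine is fast at 0 °C and touches neither double bond, so the 2E,6E geometry on which the key step depends is carried over intact.

Step 2
Reactants: 4 3-bromo-4-hydroxybenzoic acid; 5 N,N-dimethylformamide di-tert-butyl acetal
Product: 6 tert-butyl 3-bromo-4-hydroxybenzoate
Conditions: Me2NCH(OtBu)2 (3 equiv), toluene, 80 °C
Reagents that add atoms: N,N-dimethylformamide di-tert-butyl acetal (5), CN(C)C(OC(C)(C)C)OC(C)(C)C
Why: tert-Butyl esterification with a formamide acetal: the carboxylic acid protonates the acetal and its carboxylate is O-alkylated by the tert-butoxy-iminium ion, while the much less acidic phenol stays free under these base-free conditions, giving the hindered ester that must survive the later organolithium step.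

Step 3
Reactants: 3 (2E,6E)-farnesyl methyl carbonate; 6 tert-butyl 3-bromo-4-hydroxybenzoate
Product: 7 tert-butyl 3-bromo-4-{[(3S,6E)-3,7,11-trimethyldodeca-1,6,10-trien-3-yl]oxy}benzoate
Conditions: Pd2(dba)3·CHCl3 (1 mol%), N,N'-[(1S,2S)-cyclohexane-1,2-diyl]bis[2-(diphenylphosphanyl)benzamide] (3 mol%), degassed CH2Cl2, 0 °C → rt; 3 in slight excess (1.15 equiv); filtration through silica as soon as 6 is consumed
Reagents that add atoms: none
Why: The zerovalent palladium–bisphosphine complex ionises carbonate 3 with loss of CO2 to a π-allylpalladium cation whose C3 terminus carries the methyl group and the chain; the methoxide set free deprotonates phenol 6, and the phenoxide attacks that more substituted terminus from the face opposite to palladium, forming the O–C3 bond (later O1–C2). The closest known reaction type is the Tsuji–Trost asymmetric allylic O-alkylation of phenols with geranyl-type methyl carbonates to tertiary allyl aryl ethers, in which ortho-halogenated and carbonyl-substituted phenols are also established nucleophiles. No ring is formed in this step. The new stereocentre at C3 is controlled by the chiral pocket of the (S,S) ligand, which selects one enantioface of the allyl unit while the two faces interconvert through the σ-complex at the unsubstituted terminus, the pure 2E geometry keeping the chain in one defined position of the allyl. The step needs branched over linear selectivity, which the higher positive charge at the disubstituted terminus together with the ligand secures. It also needs the aryl C–Br bond and the product to stay untouched, which follows from the slow oxidative addition of triarylphosphine-bound zerovalent palladium to an aryl bromide at or below room temperature and from keeping 3 in slight excess and stopping once 6 is consumed, so that the catalyst is not left alone with the ionisable product.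

Step 4
Reactants: 7 tert-butyl 3-bromo-4-{[(3S,6E)-3,7,11-trimethyldodeca-1,6,10-trien-3-yl]oxy}benzoate
Product: 9 tert-butyl 3-bromo-4-{[(3S,6E)-1-hydroxy-3,7,11-trimethyldodeca-6,10-dien-3-yl]oxy}benzoate, via B-alkyl-9-BBN adduct 8 (not isolated)
Conditions: 9-BBN (9-borabicyclo[3.3.1]nonane, 1.3 equiv), THF, 0 °C → rt; then aq NaOAc, 30% H2O2, 0 °C → rt
Reagents that add atoms: hydrogen peroxide, OO
Why: Brown hydroboration–oxidation: 9-BBN adds to the monosubstituted vinyl group far faster than to the two trisubstituted alkenes and places boron on the terminal carbon, remote from the ether oxygen so that no eliminable β-oxyborane arises, and buffered peroxide then replaces boron by hydroxyl without affecting the tert-butyl ester, the aryl bromide or the C3 stereocentre.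

Step 5
Reactants: 9 tert-butyl 3-bromo-4-{[(3S,6E)-1-hydroxy-3,7,11-trimethyldodeca-6,10-dien-3-yl]oxy}benzoate
Product: 11 (3S,6E)-3-[2-bromo-4-(tert-butoxycarbonyl)phenoxy]-3,7,11-trimethyldodeca-6,10-dienoic acid, via aldehyde 10 (not isolated)
Conditions: TEMPO (2,2,6,6-tetramethylpiperidin-1-oxyl, 0.2 equiv), PhI(OAc)2 (2.2 equiv), MeCN/H2O (1:1), rt
Reagents that add atoms: water, O
Why: Nitroxyl-catalysed oxidation with PhI(OAc)2 as stoichiometric oxidant: the oxoammonium ion takes the primary alcohol to the aldehyde and then oxidises its hydrate to the acid in one pot, under weakly acidic conditions that leave the trisubstituted alkenes, the aryl bromide and the ester alone and offer no base to expel the aryloxide β to the carbonyl, the stereocentre not being involved.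

Step 6
Reactants: 11 (3S,6E)-3-[2-bromo-4-(tert-butoxycarbonyl)phenoxy]-3,7,11-trimethyldodeca-6,10-dienoic acid; 12 N,O-dimethylhydroxylamine hydrochloride
Product: 14 tert-butyl 3-bromo-4-({(3S,6E)-1-[methoxy(methyl)amino]-3,7,11-trimethyl-1-oxododeca-6,10-dien-3-yl}oxy)benzoate, via acyl imidazole 13 (not isolated)
Conditions: 1,1'-carbonyldiimidazole (1.2 equiv), CH2Cl2, 0 °C → rt; then MeNHOMe·HCl (1.5 equiv), rt
Reagents that add atoms: N,O-dimethylhydroxylamine hydrochloride (12), CNOC.Cl
Why: Amide formation through an acyl imidazole (carbonyldiimidazole activation): the amine hydrochloride is acylated with the released imidazole as the only base, which gives the N-methoxy-N-methylamide without a strong amine base that could trigger β-elimination of the aryloxide.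

Step 7
Reactants: 14 tert-butyl 3-bromo-4-({(3S,6E)-1-[methoxy(methyl)amino]-3,7,11-trimethyl-1-oxododeca-6,10-dien-3-yl}oxy)benzoate
Product: 17 tert-butyl (2S)-2-[(3E)-4,8-dimethylnona-3,7-dien-1-yl]-2-methyl-4-oxo-3,4-dihydro-2H-chromene-6-carboxylate, via aryllithium 15 (not isolated), via lithium hemiaminal alkoxide 16 (not isolated)
Conditions: t-BuLi (2.1 equiv), THF, −100 °C → −78 °C; AcOH in THF at −78 °C; aqueous work-up at pH ≤ 7
Reagents that add atoms: none
Why: Parham cyclisation: bromine–lithium exchange with t-BuLi at −100 °C is much faster than addition to the amide or to the hindered tert-butyl ester (the second equivalent destroys the tert-butyl bromide formed), the aryllithium closes ring B by 6-exo-trig attack on the N-methoxy-N-methylamide to form C4–C4a, and the chelated tetrahedral adduct holds until the cold acidic quench, so that no over-addition occurs and the β-aryloxy ketone is never exposed to base that could open ring B and erode C2.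

Step 8
Reactants: 17 tert-butyl (2S)-2-[(3E)-4,8-dimethylnona-3,7-dien-1-yl]-2-methyl-4-oxo-3,4-dihydro-2H-chromene-6-carboxylate
Product: 19 (2S)-2-[(3E)-4,8-dimethylnona-3,7-dien-1-yl]-2-methyl-4-oxo-3,4-dihydro-2H-chromene-6-carboxylic acid, via trimethylsilyl ester 18 (not isolated)
Conditions: TMSOTf (2 equiv), 2,6-lutidine (3 equiv), CH2Cl2, 0 °C; then dilute aq citric acid/THF, rt
Reagents that add atoms: none
Why: tert-Butyl ester cleavage by silyl triflate: TMSOTf silylates the ester carbonyl, the tert-butyl cation leaves as 2-methylpropene to 2,6-lutidine and the silyl ester is hydrolysed on mild aqueous work-up (which cleaves every O–Si bond formed), so the molecule meets neither the protic acid that would protonate the side-chain alkenes nor the base that would open the β-aryloxy ketone and racemise C2.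

**Compound list**

1 | (2E,6E)-farnesol, (2E,6E)-3,7,11-trimethyldodeca-2,6,10-trien-1-ol | CC(C)=CCC/C(C)=C/CC/C(C)=C/CO | starting material
2 | methyl chloroformate | COC(=O)Cl | starting material
3 | (2E,6E)-farnesyl methyl carbonate | CC(C)=CCC/C(C)=C/CC/C(C)=C/COC(=O)OC | intermediate
4 | 3-bromo-4-hydroxybenzoic acid | OC(=O)c1ccc(O)c(Br)c1 | starting material
5 | N,N-dimethylformamide di-tert-butyl acetal | CN(C)C(OC(C)(C)C)OC(C)(C)C | starting material
6 | tert-butyl 3-bromo-4-hydroxybenzoate | CC(C)(C)OC(=O)c1ccc(O)c(Br)c1 | intermediate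
7 | tert-butyl 3-bromo-4-{[(3S,6E)-3,7,11-trimethyldodeca-1,6,10-trien-3-yl]oxy}benzoate | CC(C)=CCC/C(C)=C/CC[C@@](C)(C=C)Oc1ccc(C(=O)OC(C)(C)C)cc1Br | intermediate
8 | B-alkyl-9-BBN adduct of 7, boron on the former terminal vinyl carbon, not isolated (same arrangement in space as 7; the formal descriptor at C3 becomes R because boron ranks below carbon) | CC(C)=CCC/C(C)=C/CC[C@@](C)(CCB1C2CCCC1CCC2)Oc1ccc(C(=O)OC(C)(C)C)cc1Br | intermediate
9 | tert-butyl 3-bromo-4-{[(3S,6E)-1-hydroxy-3,7,11-trimethyldodeca-6,10-dien-3-yl]oxy}benzoate | CC(C)=CCC/C(C)=C/CC[C@@](C)(CCO)Oc1ccc(C(=O)OC(C)(C)C)cc1Br | intermediate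
10 | tert-butyl 3-bromo-4-{[(3S,6E)-3,7,11-trimethyl-1-oxododeca-6,10-dien-3-yl]oxy}benzoate (aldehyde, not isolated) | CC(C)=CCC/C(C)=C/CC[C@@](C)(CC=O)Oc1ccc(C(=O)OC(C)(C)C)cc1Br | intermediate
11 | (3S,6E)-3-[2-bromo-4-(tert-butoxycarbonyl)phenoxy]-3,7,11-trimethyldodeca-6,10-dienoic acid | CC(C)=CCC/C(C)=C/CC[C@@](C)(CC(=O)O)Oc1ccc(C(=O)OC(C)(C)C)cc1Br | intermediate
12 | N,O-dimethylhydroxylamine hydrochloride | CNOC.Cl | starting material
13 | tert-butyl 3-bromo-4-{[(3S,6E)-1-(1H-imidazol-1-yl)-3,7,11-trimethyl-1-oxododeca-6,10-dien-3-yl]oxy}benzoate (acyl imidazole, not isolated) | CC(C)=CCC/C(C)=C/CC[C@@](C)(CC(=O)n1ccnc1)Oc1ccc(C(=O)OC(C)(C)C)cc1Br | intermediate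
14 | tert-butyl 3-bromo-4-({(3S,6E)-1-[methoxy(methyl)amino]-3,7,11-trimethyl-1-oxododeca-6,10-dien-3-yl}oxy)benzoate | CC(C)=CCC/C(C)=C/CC[C@@](C)(CC(=O)N(C)OC)Oc1ccc(C(=O)OC(C)(C)C)cc1Br | intermediate
15 | aryllithium from 14, lithium in place of bromine, C3 unchanged (not isolated) | CC(C)=CCC/C(C)=C/CC[C@@](C)(CC(=O)N(C)OC)Oc1ccc(C(=O)OC(C)(C)C)cc1[Li] | intermediate
16 | lithium alkoxide of the cyclic C4 hemiaminal, tert-butyl (2S)-2-[(3E)-4,8-dimethylnona-3,7-dien-1-yl]-4-[methoxy(methyl)amino]-2-methyl-4-(lithiooxy)-3,4-dihydro-2H-chromene-6-carboxylate, C4 configuration not defined (not isolated) | CC(C)=CCC/C(C)=C/CC[C@@]1(C)CC(O[Li])(N(C)OC)c2cc(C(=O)OC(C)(C)C)ccc2O1 | intermediate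
17 | tert-butyl (2S)-2-[(3E)-4,8-dimethylnona-3,7-dien-1-yl]-2-methyl-4-oxo-3,4-dihydro-2H-chromene-6-carboxylate | CC(C)=CCC/C(C)=C/CC[C@@]1(C)CC(=O)c2cc(C(=O)OC(C)(C)C)ccc2O1 | intermediate
18 | trimethylsilyl (2S)-2-[(3E)-4,8-dimethylnona-3,7-dien-1-yl]-2-methyl-4-oxo-3,4-dihydro-2H-chromene-6-carboxylate (not isolated) | CC(C)=CCC/C(C)=C/CC[C@@]1(C)CC(=O)c2cc(C(=O)O[Si](C)(C)C)ccc2O1 | intermediate
19 | (2S)-2-[(3E)-4,8-dimethylnona-3,7-dien-1-yl]-2-methyl-4-oxo-3,4-dihydro-2H-chromene-6-carboxylic acid | CC(C)=CCC/C(C)=C/CC[C@@]1(C)CC(=O)c2cc(C(=O)O)ccc2O1 | target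

**Step count and risks**

Total steps: 8. Longest linear sequence: 7 steps (step 1 or step 2, then steps 3 to 8).

Steps most likely to fail:

1. Step 3. What may go wrong: attack of the phenoxide at the unsubstituted allyl terminus, weak discrimination between the two faces of the allyl unit, or re-ionisation of the tertiary ether by the catalyst with loss of regio- and enantiopurity. The fallback uses no π-allyl chemistry; the stereocentre comes from a reagent-controlled epoxidation and the C–O bond from aromatic substitution. It sets out from 1. Sharpless asymmetric epoxidation (Ti(OiPr)4, L-(+)-diethyl tartrate, t-BuOOH, 4 Å molecular sieves, CH2Cl2, −20 °C) should give (2S,3S)-2,3-epoxyfarnesol F1. I2, PPh3 and imidazole convert it into 2,3-epoxyfarnesyl iodide F2, and zinc dust in ethanol opens this reductively to (3S,6E)-nerolidol F3, the C3–O bond never being broken. The potassium alkoxide of F3 (KN(SiMe3)2, THF/DMF, 0 °C → rt) then displaces fluoride, para to the ester, from tert-butyl 3-bromo-4-fluorobenzoate F4 (made from commercial 3-bromo-4-fluorobenzoic acid with 5 as in step 2). This nucleophilic aromatic substitution rejoins the route at 7.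

2. Step 7. What may go wrong: addition of the alkyllithium to the amide or the ester in competition with exchange, α-deprotonation of the amide with expulsion of the aryloxide, or protonation of the aryllithium before it cyclises. The fallback uses no organolithium and closes the ring at the aldehyde oxidation level by chromium/nickel chemistry. It sets out from 9. A copper-catalysed aromatic Finkelstein reaction (CuI, trans-N,N'-dimethylcyclohexane-1,2-diamine, NaI, dioxane, 110 °C) should give iodo alcohol F5. Dess–Martin periodinane (pyridine, CH2Cl2, 0 °C) gives iodo aldehyde F6. An intramolecular Nozaki–Hiyama–Kishi reaction (CrCl2, catalytic NiCl2, DMF, rt) forms C4–C4a and gives chroman-4-ol F7 as a mixture of C4 epimers. This is of no consequence, because a second Dess–Martin oxidation converts both epimers into 17, where the route is rejoined.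

3. Step 5. What may go wrong: a slow second oxidation that leaves the aldehyde long enough to lose the aryloxide by β-elimination, or attack of the oxoammonium ion on the electron-rich side-chain alkenes. The fallback uses two separate oxidations with other oxidants instead of one nitroxyl cycle. It sets out from 9. Dess–Martin periodinane (pyridine, CH2Cl2, 0 °C) gives aldehyde 10, this time isolated. Pinnick oxidation (NaClO2, NaH2PO4, large excess of 2-methyl-2-butene as hypochlorite scavenger, t-BuOH/H2O, 0 °C) takes it to 11, where the route is rejoined. No compound outside the list is made (F0).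

**Further compounds**

F1 | step 3 | (2S,3S)-2,3-epoxyfarnesol, [(2S,3S)-3-[(3E)-4,8-dimethylnona-3,7-dien-1-yl]-3-methyloxiran-2-yl]methanol | CC(C)=CCC/C(C)=C/CC[C@]1(C)O[C@H]1CO
F2 | step 3 | 2,3-epoxyfarnesyl iodide, (2R,3S)-3-[(3E)-4,8-dimethylnona-3,7-dien-1-yl]-2-(iodomethyl)-3-methyloxirane (same arrangement in space as F1; the C2 descriptor changes because iodine outranks oxygen) | CC(C)=CCC/C(C)=C/CC[C@]1(C)O[C@H]1CI
F3 | step 3 | (3S,6E)-nerolidol, (3S,6E)-3,7,11-trimethyldodeca-1,6,10-trien-3-ol | CC(C)=CCC/C(C)=C/CC[C@@](C)(C=C)O
F4 | step 3 | tert-butyl 3-bromo-4-fluorobenzoate | CC(C)(C)OC(=O)c1ccc(F)c(Br)c1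
F5 | step 7 | iodo alcohol, tert-butyl 4-{[(3S,6E)-1-hydroxy-3,7,11-trimethyldodeca-6,10-dien-3-yl]oxy}-3-iodobenzoate | CC(C)=CCC/C(C)=C/CC[C@@](C)(CCO)Oc1ccc(C(=O)OC(C)(C)C)cc1I
F6 | step 7 | iodo aldehyde, tert-butyl 3-iodo-4-{[(3S,6E)-3,7,11-trimethyl-1-oxododeca-6,10-dien-3-yl]oxy}benzoate | CC(C)=CCC/C(C)=C/CC[C@@](C)(CC=O)Oc1ccc(C(=O)OC(C)(C)C)cc1I
F7 | step 7 | chroman-4-ol, tert-butyl (2S)-2-[(3E)-4,8-dimethylnona-3,7-dien-1-yl]-4-hydroxy-2-methyl-3,4-dihydro-2H-chromene-6-carboxylate, both C4 epimers | CC(C)=CCC/C(C)=C/CC[C@@]1(C)CC(O)c2cc(C(=O)OC(C)(C)C)ccc2O1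
F0 | step 5 | none | none
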